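**Plan**

- Retrosynthesis: the C5–Cα bond of the propenal chain is cut first (Mizoroki–Heck). Then O1–C2 and C2–C3 of ring B are cut together (formal [4+1]), leaving a ring A sulfone that releases an ortho-quinone methide and a ring C benzylic sulfonium salt.
- Enabling feature: C2 is bonded to both O1 and C3, and O1, C7a, C3a and C3 are the four atoms of an ortho-quinone methide of ring A (O=C7a, C3a=C3). C2, carrying ring C, can therefore enter as one carbon that is a nucleophile toward C3 (ylide) and then an electrophile toward O1 (sulfonium).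
- Forward: the ring A sulfone (steps 1–4) and the chiral ring C sulfonium salt (steps 5–8) are made separately. Step 9 joins them and closes ring B, step 10 attaches the three-carbon chain at C5, and step 11 removes all masking groups.
- Stereochemistry: C2 comes from the open face of an isothiocineole-derived benzylide followed by one SN2 inversion on ring closure. C3 is set relative to C2 (trans) in the same addition, the racemic centre of the sulfone being erased in the planar methide. The E alkene comes from the Heck step.

Key step: step 9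

Assumption: the sense of induction is taken from the usual model for isothiocineole benzylides (exo S-alkylation, aryl group syn to the sulfur lone pair, attack anti to the gem-dimethyl carbon), which calls for the (1S,4S,5S) sulfide to reach (2R); should the annulation show the opposite sense, the enantiomeric sulfide is used in the same steps.

**Route**

Step 1
Reactants: 1 5-bromo-2-hydroxy-3-methoxybenzaldehyde
Product: 2 4-bromo-2-[1-hydroxy-2-(isopropoxydimethylsilyl)ethyl]-6-methoxyphenol (racemic)
Conditions: iPrOMe2SiCH2MgCl (3 equiv, from ClCH2SiMe2OiPr and Mg), THF, 0 °C to rt; aq NH4Cl; crude product carried on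
Reagents that add atoms: (isopropoxydimethylsilyl)methylmagnesium chloride, CC(C)O[Si](C)(C)C[Mg]Cl
Why: Grignard 1,2-addition of a hydroxymethyl anion equivalent to the aldehyde should proceed once the first equivalent has formed the magnesium phenoxide, as in the usual additions to free salicylaldehydes, the aryl bromide being inert to an alkylmagnesium chloride at this temperature and the new stereocentre being racemic and erased in step 9.

Step 2
Reactants: 2 4-bromo-2-[1-hydroxy-2-(isopropoxydimethylsilyl)ethyl]-6-methoxyphenol
Product: 3 4-bromo-2-(1,2-dihydroxyethyl)-6-methoxyphenol (racemic)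
Conditions: 30% H2O2, KF, KHCO3, THF/MeOH (1:1), rt
Reagents that add atoms: hydrogen peroxide, OO
Why: Tamao–Fleming oxidation should replace the C–Si bond of the alkoxysilane by C–OH under bicarbonate-buffered fluoride conditions that are mild enough to avoid Peterson elimination of the β-hydroxysilane.

Step 3
Reactants: 3 4-bromo-2-(1,2-dihydroxyethyl)-6-methoxyphenol
Product: 4 4-bromo-2-[2-(tert-butyldimethylsilyloxy)-1-hydroxyethyl]-6-methoxyphenol (racemic)
Conditions: TBSCl (1.05 equiv), imidazole (2.2 equiv), DMF, −20 to 0 °C
Reagents that add atoms: tert-butyldimethylsilyl chloride, CC(C)(C)[Si](C)(C)Cl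
Why: Silylation with a bulky chlorosilane and imidazole should select the primary aliphatic hydroxyl over the secondary benzylic one and over the doubly ortho-substituted, hydrogen-bonded phenol, as in the usual monosilylation of hydroxybenzyl alcohols.

Step 4
Reactants: 4 4-bromo-2-[2-(tert-butyldimethylsilyloxy)-1-hydroxyethyl]-6-methoxyphenol; 5 sodium p-toluenesulfinate
Product: 6 4-bromo-2-[2-(tert-butyldimethylsilyloxy)-1-(p-toluenesulfonyl)ethyl]-6-methoxyphenol (racemic)
Conditions: 5 (2 equiv), CF3CO2H (1.5 equiv), 4 Å MS, CH2Cl2, 0 °C to rt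
Reagents that add atoms: none
Why: The sulfinic acid liberated in the flask should promote loss of water from the ortho-hydroxybenzylic alcohol and capture the resulting quinone methide or benzylic cation at sulfur, the standard substitution route to 2-(1-sulfonylalkyl)phenols, in a medium no more acidic than the sulfinic acid so that the primary silyl ether should survive.

Step 5
Reactants: 7 5-hydroxyvanillin (3,4-dihydroxy-5-methoxybenzaldehyde)
Product: 8 3-methoxy-4,5-bis(methoxymethoxy)benzaldehyde
Conditions: MOMCl (3 equiv), iPr2NEt (4 equiv), CH2Cl2, 0 °C to rt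
Reagents that add atoms: chloromethyl methyl ether, COCCl
Why: O-alkylation of both catechol hydroxyls with the chloromethyl ether gives acetals that are stable to the bases and to the palladium step that follow and are removable with acid at the end.

Step 6
Reactants: 8 3-methoxy-4,5-bis(methoxymethoxy)benzaldehyde
Product: 9 [3-methoxy-4,5-bis(methoxymethoxy)phenyl]methanol
Conditions: NaBH4, MeOH, 0 °C
Reagents that add atoms: none
Why: Borohydride reduction of an aryl aldehyde to the benzylic alcohol is routine and leaves the acetals untouched.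

Step 7
Reactants: 9 [3-methoxy-4,5-bis(methoxymethoxy)phenyl]methanol
Product: 10 5-(bromomethyl)-1-methoxy-2,3-bis(methoxymethoxy)benzene
Conditions: CBr4 (1.2 equiv), PPh3 (1.25 equiv), CH2Cl2, 0 °C; filtered through a short pad and used at once
Reagents that add atoms: carbon tetrabromide, BrC(Br)(Br)Br
Why: The Appel reaction converts the benzylic alcohol into the bromide under neutral conditions that spare the acid-labile acetals, and immediate use avoids decay of the electron-rich benzylic bromide.

Step 8
Reactants: 10 5-(bromomethyl)-1-methoxy-2,3-bis(methoxymethoxy)benzene; 11 (1S,4S,5S)-isothiocineole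
Product: 12 (1S,4S,5S,6S)-6-[3-methoxy-4,5-bis(methoxymethoxy)benzyl]-4,7,7-trimethyl-6-thiabicyclo[3.2.1]octan-6-ium trifluoromethanesulfonate
Conditions: 11 (1.3 equiv), LiOSO2CF3 (5 equiv), CH2Cl2/H2O (1:1), rt; trituration with Et2O
Reagents that add atoms: lithium trifluoromethanesulfonate, [Li+].[O-]S(=O)(=O)C(F)(F)F
Why: SN2 alkylation of the sulfide by the benzylic bromide should occur only at the exo lone pair of sulfur, giving one configuration at sulfur, while exchange of bromide for the non-nucleophilic triflate in the two-phase medium prevents the reverse reaction.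

Step 9
Reactants: 6 4-bromo-2-[2-(tert-butyldimethylsilyloxy)-1-(p-toluenesulfonyl)ethyl]-6-methoxyphenol; 12 the sulfonium triflate of step 8
Product: 16 (2R,3S)-5-bromo-3-[(tert-butyldimethylsilyloxy)methyl]-7-methoxy-2-[3-methoxy-4,5-bis(methoxymethoxy)phenyl]-2,3-dihydro-1-benzofuran, via ortho-quinone methide 13 (not isolated), via sulfonium benzylide 14 (not isolated), via phenoxide betaine 15 (not isolated)
Conditions: 12 (1.4 equiv), Cs2CO3 (3 equiv), CH2Cl2/MeCN (4:1), 0 °C; 6 added over 2 h by syringe pump; then rt
Reagents that add atoms: none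
Why: Proposed new method: Cs2CO3 deprotonates the phenol of 6, which expels p-toluenesulfinate to give the (E)-ortho-quinone methide 13, and also deprotonates 12 to the benzylide 14; the ylide carbon adds to the exocyclic methide carbon (the future C3), restoring the aromaticity of ring A in the betaine 15, whose phenoxide then displaces the sulfide at the benzylic carbon. The closest known reactions are the [4+1] annulations of ortho-quinone methides released from 2-(1-sulfonylalkyl)phenols with sulfonium ylides, which give trans-2,3-dihydrobenzofurans, and the epoxidations, aziridinations and cyclopropanations of isothiocineole-derived benzylides; an alkyl-substituted methide combined with a chiral semi-stabilised benzylide has not been shown. Ring B closes by a 5-exo-tet SN2 displacement in which O1 attacks C2 anti to sulfur. C2 is controlled by the rigid isothiocineole scaffold, which is alkylated at one sulfur lone pair only, fixes the ylide conformation and shields one face of the ylide carbon, the configuration so created being inverted once on closure; C3 is fixed in the same, effectively irreversible C–C bond formation, the approach that keeps ring C away from the silyloxymethyl group giving the betaine that closes to the trans product. The step needs capture of the methide to outrun its tautomerisation to a vinylphenol and needs a clean SN2 closure: the silyl ether offers no hydrogen bond to the methide oxygen, so the E geometry, which cannot undergo a 1,5-hydrogen shift, should prevail; slow addition of 6 keeps the methide dilute in excess ylide; and the MOM acetals in place of a free para-phenol on ring C keep the C2–S bond from ionising.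

Step 10
Reactants: 16 the bromodihydrobenzofuran of step 9; 17 acrolein diethyl acetal
Product: 18 (2R,3S)-3-[(tert-butyldimethylsilyloxy)methyl]-5-[(1E)-3,3-diethoxyprop-1-en-1-yl]-7-methoxy-2-[3-methoxy-4,5-bis(methoxymethoxy)phenyl]-2,3-dihydro-1-benzofuran
Conditions: Pd(OAc)2 (5 mol %), nBu4NOAc (2 equiv), K2CO3 (1.5 equiv), KCl (1 equiv), 17 (3 equiv), DMF, 90 °C; aqueous work-up without acid, chromatography on Et3N-treated silica
Reagents that add atoms: none
Why: Mizoroki–Heck coupling under phosphine-free tetraalkylammonium acetate conditions, which are known to turn aryl bromides and acrolein diethyl acetal into cinnamaldehyde acetals, should proceed by oxidative addition of the aryl bromide to zerovalent palladium formed from Pd(OAc)2, syn insertion and syn β-hydride elimination toward the benzylic hydrogen, which gives the E alkene.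

Step 11
Reactants: 18 the diethyl acetal of step 10
Product: 19 Cassyformin, (2E)-3-[(2R,3S)-2-(3,4-dihydroxy-5-methoxyphenyl)-3-(hydroxymethyl)-7-methoxy-2,3-dihydro-1-benzofuran-5-yl]prop-2-enal
Conditions: 3 M aq HCl, THF, 40 °C, under argon
Reagents that add atoms: water, O
Why: Aqueous acid should hydrolyse the conjugated acetal to the enal, the primary silyl ether to the alcohol and both aryl methoxymethyl acetals to the catechol in one operation, without touching either stereocentre.

**Compound list**

1 | 5-bromo-2-hydroxy-3-methoxybenzaldehyde | COc1cc(Br)cc(C=O)c1O | starting material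
2 | 4-bromo-2-[1-hydroxy-2-(isopropoxydimethylsilyl)ethyl]-6-methoxyphenol, racemic | COc1cc(Br)cc(C(O)C[Si](C)(C)OC(C)C)c1O | intermediate
3 | 4-bromo-2-(1,2-dihydroxyethyl)-6-methoxyphenol, racemic | COc1cc(Br)cc(C(O)CO)c1O | intermediate
4 | 4-bromo-2-[2-(tert-butyldimethylsilyloxy)-1-hydroxyethyl]-6-methoxyphenol, racemic | COc1cc(Br)cc(C(O)CO[Si](C)(C)C(C)(C)C)c1O | intermediate
5 | sodium p-toluenesulfinate | Cc1ccc(S(=O)[O-])cc1.[Na+] | starting material
6 | 4-bromo-2-[2-(tert-butyldimethylsilyloxy)-1-(p-toluenesulfonyl)ethyl]-6-methoxyphenol, racemic | COc1cc(Br)cc(C(CO[Si](C)(C)C(C)(C)C)S(=O)(=O)c2ccc(C)cc2)c1O | intermediate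
7 | 5-hydroxyvanillin (3,4-dihydroxy-5-methoxybenzaldehyde) | COc1cc(C=O)cc(O)c1O | starting material
8 | 3-methoxy-4,5-bis(methoxymethoxy)benzaldehyde | COc1cc(C=O)cc(OCOC)c1OCOC | intermediate
9 | [3-methoxy-4,5-bis(methoxymethoxy)phenyl]methanol | COc1cc(CO)cc(OCOC)c1OCOC | intermediate
10 | 5-(bromomethyl)-1-methoxy-2,3-bis(methoxymethoxy)benzene | COc1cc(CBr)cc(OCOC)c1OCOC | intermediate
11 | (1S,4S,5S)-isothiocineole, (1S,4S,5S)-4,7,7-trimethyl-6-thiabicyclo[3.2.1]octane (commercial; also one step from (S)-limonene, sulfur and γ-terpinene) | C[C@H]1CC[C@H]2C[C@@H]1SC2(C)C | starting material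
12 | (1S,4S,5S,6S)-6-[3-methoxy-4,5-bis(methoxymethoxy)benzyl]-4,7,7-trimethyl-6-thiabicyclo[3.2.1]octan-6-ium trifluoromethanesulfonate, benzyl group exo on sulfur | C[C@H]1CC[C@H]2C[C@@H]1[S@+](Cc3cc(OC)c(OCOC)c(OCOC)c3)C2(C)C.[O-]S(=O)(=O)C(F)(F)F | intermediate
13 | (6E)-4-bromo-6-[2-(tert-butyldimethylsilyloxy)ethylidene]-2-methoxycyclohexa-2,4-dien-1-one, the ortho-quinone methide (not isolated) | COC1=CC(Br)=C/C(=C\CO[Si](C)(C)C(C)(C)C)C1=O | intermediate
14 | sulfonium benzylide formed from 12 by loss of the benzylic proton (not isolated) | C[C@H]1CC[C@H]2C[C@@H]1[S@+]([CH-]c3cc(OC)c(OCOC)c(OCOC)c3)C2(C)C | intermediate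
15 | phenoxide betaine: the (1S,2S)-1-aryl-2-(5-bromo-3-methoxy-2-oxidophenyl)-3-(tert-butyldimethylsilyloxy)propyl group on the sulfonium sulfur of the isothiocineole scaffold, aryl = 3-methoxy-4,5-bis(methoxymethoxy)phenyl (not isolated) | C[C@H]1CC[C@H]2C[C@@H]1[S@+]([C@H](c3cc(OC)c(OCOC)c(OCOC)c3)[C@H](CO[Si](C)(C)C(C)(C)C)c4cc(Br)cc(OC)c4[O-])C2(C)C | intermediate
16 | (2R,3S)-5-bromo-3-[(tert-butyldimethylsilyloxy)methyl]-7-methoxy-2-[3-methoxy-4,5-bis(methoxymethoxy)phenyl]-2,3-dihydro-1-benzofuran (trans) | COc1cc([C@@H]2Oc3c(OC)cc(Br)cc3[C@H]2CO[Si](C)(C)C(C)(C)C)cc(OCOC)c1OCOC | intermediate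
17 | acrolein diethyl acetal (3,3-diethoxyprop-1-ene) | C=CC(OCC)OCC | starting material
18 | (2R,3S)-3-[(tert-butyldimethylsilyloxy)methyl]-5-[(1E)-3,3-diethoxyprop-1-en-1-yl]-7-methoxy-2-[3-methoxy-4,5-bis(methoxymethoxy)phenyl]-2,3-dihydro-1-benzofuran | COc1cc([C@@H]2Oc3c(OC)cc(/C=C/C(OCC)OCC)cc3[C@H]2CO[Si](C)(C)C(C)(C)C)cc(OCOC)c1OCOC | intermediate
19 | Cassyformin, (2E)-3-[(2R,3S)-2-(3,4-dihydroxy-5-methoxyphenyl)-3-(hydroxymethyl)-7-methoxy-2,3-dihydro-1-benzofuran-5-yl]prop-2-enal | COc1cc([C@@H]2Oc3c(OC)cc(/C=C/C=O)cc3[C@H]2CO)cc(O)c1O | target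

**Step count**

Total: 11 steps. Longest linear sequence: 7 steps (steps 5–8, then 9–11; the ring A branch, steps 1–4 then 9–11, is equally long).

**Steps most likely to fail**

1. Step 9 (proposed new method). The process at risk is facial discrimination in the ylide addition, together with partial ionisation of the C2–S bond before closure and tautomerisation of the methide before capture; any of these would lower enantiomeric purity or conversion. The fallback replaces asymmetric induction by resolution and sets out from 10 and 6. Bromide 10 and tetrahydrothiophene (acetone, rt) should give the achiral salt 1-[3-methoxy-4,5-bis(methoxymethoxy)benzyl]tetrahydrothiophen-1-ium bromide F1. F1 and 6 with Cs2CO3 in CH2Cl2, the established achiral annulation of sulfonium ylides with ortho-quinone methides, should give racemic trans-5-bromo-3-[(tert-butyldimethylsilyloxy)methyl]-7-methoxy-2-[3-methoxy-4,5-bis(methoxymethoxy)phenyl]-2,3-dihydro-1-benzofuran F2. Preparative chromatography on a chiral stationary phase then delivers the (2R,3S) enantiomer, and the route is rejoined at 16.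

2. Step 10. The processes at risk are slow oxidative addition of the electron-rich aryl bromide and β-hydride elimination toward the acetal carbon, which would end in a saturated ester after hydrolysis. The fallback builds the chain by carbonyl olefination and sets out from 16. Bromine–lithium exchange (n-BuLi, THF, −78 °C) and quenching with DMF should give (2R,3S)-3-[(tert-butyldimethylsilyloxy)methyl]-7-methoxy-2-[3-methoxy-4,5-bis(methoxymethoxy)phenyl]-2,3-dihydro-1-benzofuran-5-carbaldehyde F3. A Wittig reaction with Ph3P=CHCHO (toluene, 80 °C) should give the protected enal (2E)-3-[(2R,3S)-3-[(tert-butyldimethylsilyloxy)methyl]-7-methoxy-2-[3-methoxy-4,5-bis(methoxymethoxy)phenyl]-2,3-dihydro-1-benzofuran-5-yl]prop-2-enal F4. F4 under the acid conditions of step 11 rejoins the route at 19.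

3. Step 11. The process at risk is acid-induced heterolysis of the O1–C2 bond once the para hydroxyl of ring C is free (ring opening or epimerisation at C2), along with acid-mediated decay of the enal. The fallback is a staged deprotection that avoids strong protic acid at that stage and sets out from 18. AcOH/THF/H2O (3:1:1) at rt should hydrolyse only the acetal and the silyl ether, giving (2E)-3-[(2R,3S)-3-(hydroxymethyl)-7-methoxy-2-[3-methoxy-4,5-bis(methoxymethoxy)phenyl]-2,3-dihydro-1-benzofuran-5-yl]prop-2-enal F5. The MOM acetals are then exchanged with TMSOTf/2,2'-bipyridyl (CH2Cl2, 0 °C) and the resulting trimethylsilyl ethers hydrolysed by water at neutral pH, which rejoins the route at 19.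

**Further compounds**

F1 | step 9 | 1-[3-methoxy-4,5-bis(methoxymethoxy)benzyl]tetrahydrothiophen-1-ium bromide | COc1cc(C[S+]2CCCC2)cc(OCOC)c1OCOC.[Br-]
F2 | step 9 | racemic trans-5-bromo-3-[(tert-butyldimethylsilyloxy)methyl]-7-methoxy-2-[3-methoxy-4,5-bis(methoxymethoxy)phenyl]-2,3-dihydro-1-benzofuran (both enantiomers) | COc1cc([C@@H]2Oc3c(OC)cc(Br)cc3[C@H]2CO[Si](C)(C)C(C)(C)C)cc(OCOC)c1OCOC.COc1cc([C@H]2Oc3c(OC)cc(Br)cc3[C@@H]2CO[Si](C)(C)C(C)(C)C)cc(OCOC)c1OCOC
F3 | step 10 | (2R,3S)-3-[(tert-butyldimethylsilyloxy)methyl]-7-methoxy-2-[3-methoxy-4,5-bis(methoxymethoxy)phenyl]-2,3-dihydro-1-benzofuran-5-carbaldehyde | COc1cc([C@@H]2Oc3c(OC)cc(C=O)cc3[C@H]2CO[Si](C)(C)C(C)(C)C)cc(OCOC)c1OCOC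
F4 | step 10 | (2E)-3-[(2R,3S)-3-[(tert-butyldimethylsilyloxy)methyl]-7-methoxy-2-[3-methoxy-4,5-bis(methoxymethoxy)phenyl]-2,3-dihydro-1-benzofuran-5-yl]prop-2-enal | COc1cc([C@@H]2Oc3c(OC)cc(/C=C/C=O)cc3[C@H]2CO[Si](C)(C)C(C)(C)C)cc(OCOC)c1OCOC
F5 | step 11 | (2E)-3-[(2R,3S)-3-(hydroxymethyl)-7-methoxy-2-[3-methoxy-4,5-bis(methoxymethoxy)phenyl]-2,3-dihydro-1-benzofuran-5-yl]prop-2-enal | COc1cc([C@@H]2Oc3c(OC)cc(/C=C/C=O)cc3[C@H]2CO)cc(OCOC)c1OCOC
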